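**Retrosyn­thetic overview**
1. The plan rests on ring B (the oxepene, 1-benzoxepine numbering): C2 carries O1, H and CH2Br, so it is the carbon of a bromoacetaldehyde acetal, and its neighbour C3 is the α-carbon of an enal C4=C3–CHO, which a 1,2-reduction turns into the C3–CH2OH of the target.
2. C2–C3 is cut: ring B closes last, when C3 of the enal in 13 (made nucleophilic by a sulfide) attacks the C2 oxocarbenium ion that a silyl triflate releases from the bromoacetal on O1.
3. Enal 13 comes from cross-metathesis of the allyl group of 11 with crotonaldehyde; bromoacetal 11 from tertiary alcohol 9, ethyl vinyl ether and NBS; 9 from lactol 8 by methylenation.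
4. Ring A closes first: a Cp2TiCl-catalysed 6-exo radical cyclisation of epoxy enoate 4 (from (S)-linalool by Shi epoxidation and acrylate cross-metathesis) sets C5a; in the cis lactone 6 the C7 alcohol is converted to the bromide with inversion.
5. Ring order: ring A (step 3, with a temporary γ-lactone), then ring B (step 9); a Luche reduction ends the route.

Key step: step 9

Remark: (S)-(+)-linalool is assumed to be bought in high enantiomeric purity; any (R)-antipode becomes a diastereomer after the reagent-controlled epoxidation and should be removed at lactone 6.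

**Step 1**
Reactants: 1 (S)-linalool
Product: 2 (3S)-5-[(2R)-3,3-dimethyloxiran-2-yl]-3-methylpent-1-en-3-ol
Conditions: D-fructose-derived Shi ketone (0.3 equiv), KHSO5 (Oxone), K2CO3, Bu4NHSO4, MeCN/CH2(OMe)2, aq. Na2B4O7/Na2(EDTA) buffer (pH 10.5), 0 °C
Reagents that add atoms: potassium peroxymonosulfate KHSO5, [K+].[O-]S(=O)(=O)OO
Why: Shi epoxidation: the dioxirane of the D-fructose-derived ketone attacks only the electron-rich trisubstituted C6=C7 bond (the vinyl group stays) and its spiro transition state should give the (6R)-epoxide under reagent control, independent of the remote C3 centre.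

**Step 2**
Reactants: 2 (3S)-5-[(2R)-3,3-dimethyloxiran-2-yl]-3-methylpent-1-en-3-ol; 3 methyl acrylate
Product: 4 methyl (2E,4S)-6-[(2R)-3,3-dimethyloxiran-2-yl]-4-hydroxy-4-methylhex-2-enoate
Conditions: second-generation Hoveyda–Grubbs catalyst (5 mol%), methyl acrylate (5 equiv), CH2Cl2, 40 °C
Reagents that add atoms: none
Why: Olefin cross-metathesis: with the trisubstituted alkene already epoxidised no ring-closing path to a cyclopentenol remains, the free tertiary allylic alcohol is a competent partner for excess acrylate, and the enoate should form as the E isomer with both stereocentres untouched.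

**Step 3**
Reactants: 4 methyl (2E,4S)-6-[(2R)-3,3-dimethyloxiran-2-yl]-4-hydroxy-4-methylhex-2-enoate
Product: 6 (3aR,5R,7aS)-5-hydroxy-4,4,7a-trimethylhexahydro-1-benzofuran-2(3H)-one, via dihydroxy ester 5 (not isolated)
Conditions: Cp2TiCl2 (0.2 equiv), Mn dust, 2,4,6-collidine·HCl, THF, rt; then p-TsOH·H2O (cat.), CH2Cl2, rt
Reagents that add atoms: none
Why: Reductive epoxide opening with radical cyclisation (Nugent–RajanBabu reaction, Gansäuer catalytic conditions): Cp2TiCl opens the epoxide at the tertiary carbon, the β-titanoxy radical adds 6-exo-trig to the enoate β-carbon through a chair with the titanoxy group, the carbinol methyl and the acceptor equatorial, which sets the CH2CO2Me arm cis to both oxygens, and the cis γ-hydroxy ester 5 then lactonises under acid.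

**Step 4**
Reactants: 6 (3aR,5R,7aS)-5-hydroxy-4,4,7a-trimethylhexahydro-1-benzofuran-2(3H)-one
Product: 7 (3aR,5S,7aS)-5-bromo-4,4,7a-trimethylhexahydro-1-benzofuran-2(3H)-one
Conditions: CBr4 (3 equiv), PPh3 (3 equiv), toluene, 70 °C
Reagents that add atoms: carbon tetrabromide, BrC(Br)(Br)Br
Why: Appel reaction: bromide displaces the oxyphosphonium group of the equatorial neopentyl-type alcohol with inversion (SN2), so Br becomes axial and trans to the CH2 arm at C3a, while the lactone keeps the tertiary oxygen and the ester out of the reaction.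

**Step 5**
Reactants: 7 (3aR,5S,7aS)-5-bromo-4,4,7a-trimethylhexahydro-1-benzofuran-2(3H)-one
Product: 8 (3aR,5S,7aS)-5-bromo-4,4,7a-trimethyloctahydro-1-benzofuran-2-ol (both anomers)
Conditions: iBu2AlH (1.1 equiv), CH2Cl2, −78 °C; then aq. KNaC4H4O6
Reagents that add atoms: none
Why: Partial reduction of a γ-lactone with iBu2AlH stops at the tetrahedral aluminium alkoxide at low temperature and gives the lactol on work-up; the secondary bromide is inert at −78 °C and no ring stereocentre is touched.

**Step 6**
Reactants: 8 (3aR,5S,7aS)-5-bromo-4,4,7a-trimethyloctahydro-1-benzofuran-2-ol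
Product: 9 (1S,2R,4S)-4-bromo-1,3,3-trimethyl-2-(prop-2-en-1-yl)cyclohexan-1-ol
Conditions: Ph3PCH3Br (3 equiv), n-BuLi (2.9 equiv), THF, 0 °C; then 8, 0 °C → rt
Reagents that add atoms: methylenetriphenylphosphorane (made in the flask from methyltriphenylphosphonium bromide and n-BuLi), C=P(c1ccccc1)(c1ccccc1)c1ccccc1
Why: Wittig methylenation of the lactol through its open hydroxy aldehyde form gives the allyl arm and frees the tertiary alcohol; the lithium alkoxide is kept cold so that it neither displaces nor eliminates the hindered bromide.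

**Step 7**
Reactants: 9 (1S,2R,4S)-4-bromo-1,3,3-trimethyl-2-(prop-2-en-1-yl)cyclohexan-1-ol; 10 ethyl vinyl ether
Product: 11 (1S,2R,4S)-4-bromo-1-(2-bromo-1-ethoxyethoxy)-1,3,3-trimethyl-2-(prop-2-en-1-yl)cyclohexane (acetal carbon as both epimers)
Conditions: ethyl vinyl ether (5 equiv), NBS (1.5 equiv), CH2Cl2, −40 → 0 °C
Reagents that add atoms: N-bromosuccinimide, O=C1CCC(=O)N1Br
Why: Haloacetalisation (the bromoacetal formation used for Ueno–Stork precursors): NBS brominates the vinyl ether far faster than the monosubstituted alkene and the tertiary alcohol traps the α-bromo oxocarbenium ion under neutral conditions, which puts C2 with its CH2Br on O1; the acetal epimers do not matter because this carbon becomes planar in step 9.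

**Step 8**
Reactants: 11 (1S,2R,4S)-4-bromo-1-(2-bromo-1-ethoxyethoxy)-1,3,3-trimethyl-2-(prop-2-en-1-yl)cyclohexane; 12 (E)-crotonaldehyde
Product: 13 (2E)-4-[(1R,2S,5S)-5-bromo-2-(2-bromo-1-ethoxyethoxy)-2,6,6-trimethylcyclohexyl]but-2-enal (acetal carbon as both epimers)
Conditions: second-generation Hoveyda–Grubbs catalyst (5 mol%), crotonaldehyde (8 equiv), CH2Cl2, 40 °C
Reagents that add atoms: none
Why: Olefin cross-metathesis of a monosubstituted alkene with an excess of an enal partner should give the E-enal and propene; the alkyl bromides and the acetal are inert to the ruthenium carbene.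

**Step 9**
Reactants: 13 (2E)-4-[(1R,2S,5S)-5-bromo-2-(2-bromo-1-ethoxyethoxy)-2,6,6-trimethylcyclohexyl]but-2-enal
Product: 15 (2R,5aR,7S,9aS)-7-bromo-2-(bromomethyl)-6,6,9a-trimethyl-2,5,5a,6,7,8,9,9a-octahydro-1-benzoxepine-3-carbaldehyde, via cyclised sulfonium triflate 14 (not isolated)
Conditions: Me2S (3 equiv), Me3SiOTf (1.5 equiv), CH2Cl2 (0.01 M), −78 → −30 °C; then DBU (4 equiv), −30 → 0 °C
Reagents that add atoms: none
Why: Proposed new method: Me3SiOTf silylates the unhindered ethoxy oxygen of the mixed acetal and expels EtOSiMe3 to leave the 2-bromoethylidene oxocarbenium ion on O1, while Me2S adds to C4 of the silyl-activated enal and turns it into a β-sulfonio silyl enol ether whose only nucleophilic carbon is C3; C3 attacks C2, the silyl group is released, and DBU then removes H3 so that Me2S leaves from C4 (E1cB) and the C3=C4 enal returns. The closest known reaction types are the intermolecular sulfide/silyl triflate-mediated Morita–Baylis–Hillman-type coupling of enals and enones with acetals and the amine- or phosphine-catalysed intramolecular Morita–Baylis–Hillman closure of five- and six-membered rings; an intramolecular closure on an acetal-derived oxocarbenium ion, and to a seven-membered ring, is without precedent. Ring B closes in a 7-(enolexo)-endo-trig mode, with O1=C2 inside the new ring and the enol C=C outside it, under high dilution. The new stereocentre C2 is set by the substrate alone: the (E)-oxocarbenium ion keeps CH2Br anti to C9a (pseudo-equatorial) and the short C5–C4 tether from C5a lets C3 reach one face only for a given ring A chair; a model analysis suggests that the chair with O1 equatorial and C5 axial leads to the required epimer (CH2Br cis to the C9a methyl) and the other chair to the C2 epimer, so the sense and level of this selectivity are the open point of the step. The step also needs ionisation toward O1 (loss of ethoxide, not of the tertiary alkoxide), which the steric shielding of the tertiary oxygen should secure, and C–C bond formation at C3 without diversion of O1 into a tetrahydrofuran, which is secured because C2 is already bonded to O1, the oxocarbenium ion has no allylic position, and the electron-poor enal cannot act as a Prins nucleophile.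

**Step 10**
Reactants: 15 (2R,5aR,7S,9aS)-7-bromo-2-(bromomethyl)-6,6,9a-trimethyl-2,5,5a,6,7,8,9,9a-octahydro-1-benzoxepine-3-carbaldehyde
Product: 16 [(2R,5aR,7S,9aS)-7-bromo-2-(bromomethyl)-6,6,9a-trimethyl-2,5,5a,6,7,8,9,9a-octahydro-1-benzoxepin-3-yl]methanol
Conditions: NaBH4, CeCl3·7H2O, MeOH, −20 °C
Reagents that add atoms: none
Why: Luche reduction: NaBH4 with CeCl3 reduces the enal 1,2 to the allylic alcohol without touching the alkene, the ether or the two alkyl bromides, and no stereocentre changes.

**Compound list**
1 | (S)-linalool, (3S)-3,7-dimethylocta-1,6-dien-3-ol | C=C[C@@](C)(O)CCC=C(C)C | starting material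
2 | (3S)-5-[(2R)-3,3-dimethyloxiran-2-yl]-3-methylpent-1-en-3-ol | C=C[C@@](C)(O)CC[C@H]1OC1(C)C | intermediate
3 | methyl acrylate | C=CC(=O)OC | starting material
4 | methyl (2E,4S)-6-[(2R)-3,3-dimethyloxiran-2-yl]-4-hydroxy-4-methylhex-2-enoate | COC(=O)/C=C/[C@@](C)(O)CC[C@H]1OC1(C)C | intermediate
5 | methyl 2-[(1R,2S,5R)-2,5-dihydroxy-2,6,6-trimethylcyclohexyl]acetate | CC1(C)[C@@H](CC(=O)OC)[C@@](C)(O)CC[C@H]1O | intermediate (not isolated)
6 | (3aR,5R,7aS)-5-hydroxy-4,4,7a-trimethylhexahydro-1-benzofuran-2(3H)-one | CC1(C)[C@H]2CC(=O)O[C@@]2(C)CC[C@H]1O | intermediate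
7 | (3aR,5S,7aS)-5-bromo-4,4,7a-trimethylhexahydro-1-benzofuran-2(3H)-one | CC1(C)[C@H]2CC(=O)O[C@@]2(C)CC[C@@H]1Br | intermediate
8 | (3aR,5S,7aS)-5-bromo-4,4,7a-trimethyloctahydro-1-benzofuran-2-ol (both anomers) | CC1(C)[C@H]2CC(O)O[C@@]2(C)CC[C@@H]1Br | intermediate
9 | (1S,2R,4S)-4-bromo-1,3,3-trimethyl-2-(prop-2-en-1-yl)cyclohexan-1-ol | CC1(C)[C@@H](CC=C)[C@@](C)(O)CC[C@@H]1Br | intermediate
10 | ethyl vinyl ether | C=COCC | starting material
11 | (1S,2R,4S)-4-bromo-1-(2-bromo-1-ethoxyethoxy)-1,3,3-trimethyl-2-(prop-2-en-1-yl)cyclohexane (acetal epimers) | CC1(C)[C@@H](CC=C)[C@@](C)(OC(CBr)OCC)CC[C@@H]1Br | intermediate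
12 | (E)-crotonaldehyde | C/C=C/C=O | starting material
13 | (2E)-4-[(1R,2S,5S)-5-bromo-2-(2-bromo-1-ethoxyethoxy)-2,6,6-trimethylcyclohexyl]but-2-enal (acetal epimers) | CC1(C)[C@@H](C/C=C/C=O)[C@@](C)(OC(CBr)OCC)CC[C@@H]1Br | intermediate
14 | [(2R,5aR,7S,9aS)-7-bromo-2-(bromomethyl)-3-formyl-6,6,9a-trimethyldecahydro-1-benzoxepin-4-yl]dimethylsulfonium trifluoromethanesulfonate (C3 and C4 as mixtures) | CC1(C)[C@H]2CC([S+](C)C)C(C=O)[C@H](CBr)O[C@@]2(C)CC[C@@H]1Br.[O-]S(=O)(=O)C(F)(F)F | intermediate (not isolated)
15 | (2R,5aR,7S,9aS)-7-bromo-2-(bromomethyl)-6,6,9a-trimethyl-2,5,5a,6,7,8,9,9a-octahydro-1-benzoxepine-3-carbaldehyde | CC1(C)[C@H]2CC=C(C=O)[C@H](CBr)O[C@@]2(C)CC[C@@H]1Br | intermediate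
16 | [(2R,5aR,7S,9aS)-7-bromo-2-(bromomethyl)-6,6,9a-trimethyl-2,5,5a,6,7,8,9,9a-octahydro-1-benzoxepin-3-yl]methanol | CC1(C)[C@H]2CC=C(CO)[C@H](CBr)O[C@@]2(C)CC[C@@H]1Br | target

**Step count**
Total steps: 10. Longest linear sequence: 10 steps from (S)-linalool (1).

**Steps most likely to fail**

1. Step 9 (proposed new method). The ring may close through the other ring A chair and so on the wrong face of the oxocarbenium ion, giving the C2 epimer. The tertiary alkyl oxocarbenium ion may also lose the ring A cation before C3 reaches it. The fallback uses known reactions only and runs from 11 to 16. The acetal of 11 is coupled with acrolein under the established intermolecular Me2S/Me3SiOTf conditions, followed by DBU, to give the 2-methylidene aldehyde F1, whose two epimers at the ether carbon are separated. NaBH4/CeCl3·7H2O then gives the allylic alcohol F2. Ring-closing metathesis between the allyl group and the 1,1-disubstituted alkene (second-generation Grubbs catalyst, CH2Cl2, 40 °C) forms C3=C4 and gives 16 directly, so the ring closure no longer sets C2.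

2. Step 4. The oxyphosphonium intermediate may ionise with a 1,2-shift of the antiperiplanar ring bond (ring contraction) faster than bromide enters at the neopentyl carbon. The fallback runs from 6 to 7. The alcohol is first converted to the triflate F3 (Tf2O, pyridine, CH2Cl2, −20 °C). The triflate is then displaced in a separate SN2 step by soluble bromide (Bu4NBr, toluene, 0 °C → rt) under non-ionising conditions, with the same inversion.

3. Step 3. The β-titanoxy radical may be reduced by a second Cp2TiCl before it adds to the hindered enoate carbon, which would give the acyclic allylic alcohol, or the chair preference may be low. The fallback runs from 4 to 6. The epoxide is opened to the tertiary bromohydrin F4 (MgBr2·OEt2, Et2O, −30 °C). The tertiary radical is then generated without a reducing metal ((Me3Si)3SiH, AIBN, toluene, 80 °C), so that it persists until the 6-exo Giese cyclisation. This gives the same dihydroxy ester 5, which is lactonised to 6 as in the main route.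

**Further compounds**
F1 | step 9 | (3R)-4-bromo-3-{[(1S,2R,4S)-4-bromo-1,3,3-trimethyl-2-(prop-2-en-1-yl)cyclohexyl]oxy}-2-methylidenebutanal | CC1(C)[C@@H](CC=C)[C@@](C)(O[C@@H](CBr)C(=C)C=O)CC[C@@H]1Br
F2 | step 9 | (3R)-4-bromo-3-{[(1S,2R,4S)-4-bromo-1,3,3-trimethyl-2-(prop-2-en-1-yl)cyclohexyl]oxy}-2-methylidenebutan-1-ol | CC1(C)[C@@H](CC=C)[C@@](C)(O[C@@H](CBr)C(=C)CO)CC[C@@H]1Br
F3 | step 4 | (3aR,5R,7aS)-4,4,7a-trimethyl-2-oxooctahydro-1-benzofuran-5-yl trifluoromethanesulfonate | CC1(C)[C@H]2CC(=O)O[C@@]2(C)CC[C@H]1OS(=O)(=O)C(F)(F)F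
F4 | step 3 | methyl (2E,4S,7R)-8-bromo-4,7-dihydroxy-4,8-dimethylnon-2-enoate | COC(=O)/C=C/[C@@](C)(O)CC[C@@H](O)C(C)(C)Br
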